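Readings and results were computed with constants of no real substance.

Amounts first: blue and amber are charged alike, with substrate 0.050 M, reagent 0.0750 M and free catalyst 0.24 mM, and they differ in time, 4.0 min against 12 min. The autumn run has the same substrate and reagent but 0.12 mM of free catalyst.

| flask | substrate | reagent | free catalyst | remark | time |
|---|---|---|---|---|---|
| noon | 0.034 M | 0.075 M | 0.24 mM | run made earlier |  |
| dawn | 0.075 M | 0.075 M | 0.24 mM | run made earlier |  |
| autumn | 0.050 M | 0.075 M | 0.12 mM | run made earlier |  |
| blue | 0.050 M | 0.0750 M | 0.24 mM |  | 4.0 min |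
| amber | 0.050 M | 0.0750 M | 0.24 mM |  | 12 min |

| run | time / min | substrate / % | catalyst intermediate D / % | product / % | catalyst intermediate C / % |
|---|---|---|---|---|---|
| noon | 0.250 | 93.3 | 0 | 5.5 | 0.7 |
| noon | 0.417 | 89.2 | 0 | 9.4 | 0.5 |
| noon | 0.667 | 84.4 | 1.0 | 15.0 | 0.9 |
| noon | 1.33 | 75.2 | 1.5 | 24.8 | 1.1 |
| noon | 2.00 | 66.9 | 0 | 31.0 | 1.9 |
| noon | 3.00 | 57.9 | 0 | 41.2 | 0.5 |
| dawn | 0.250 | 95.8 | 0.4 | 3.6 | 0.2 |
| dawn | 0.417 | 95.3 | 0 | 5.6 | 0 |
| dawn | 0.667 | 90.9 | 0.2 | 8.8 | 0.3 |
| dawn | 1.33 | 85.1 | 0.2 | 14.9 | 0.5 |
| dawn | 2.00 | 79.8 | 0.5 | 19.2 | 0.4 |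
| dawn | 3.00 | 74.4 | 0.1 | 25.6 | 0 |
| autumn | 0.250 | 96.8 | 0 | 2.0 | 0 |
| autumn | 0.500 | 94.3 | 0.4 | 4.9 | 0 |
| autumn | 0.833 | 93.7 | 0.1 | 7.3 | 0.3 |
| autumn | 1.50 | 87.2 | 0 | 12.9 | 0 |
| autumn | 3.00 | 79.4 | 0 | 21.3 | 0 |

(readings scatter by 0.5 percentage points)

- a reading or a percentage of product counts all its forms, free or not

- which of these there is most of at the end, counted by the substrate in it, blue (catalyst intermediate D / catalyst intermediate C / substrate / product)
- which of these there is most of at the end, counted by the substrate in it, amber (catalyst intermediate D / catalyst intermediate C / substrate / product)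
- final amount of the leader among these, as a percentage of the substrate charged, in blue
- final amount of the leader among these, as a percentage of the substrate charged, in amber

**What do you carry from the runs to these flasks?** Two measures. The dose D is the free catalyst charged times the time. The burn B is the natural logarithm of substrate charged over substrate left.

**Why the dose?** I assume that a catalyst turns over without being used up, so with less of it the same course takes longer. As a check, autumn at 3.00 min shows 21.3% product, between noon's 24.8% and dawn's 14.9% at 1.33 min, and its substrate charge lies between theirs. So autumn can stand in for blue and amber, at a smaller dose.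

**How does B grow with D?** As a power, a straight line in logarithms. Its slope n, the log slope, is the number of decades B rises per decade of D. In autumn, B goes from 0.137 at 1.50 min to 0.231 at 3.00 min, so n = 0.752.

**That is two scattered readings. Why trust it?** Dawn and noon have no reading at 1.50 min, so I take their nearest pair of times, 1.33 min and 3.00 min, which gives 0.745 in dawn and 0.800 in noon. Amber remains the weaker reckoning, since its dose is larger than autumn's last.

**Reckon it.** Blue's dose is 2.67 times autumn's last, or 0.427 of a decade, so B = 0.482 and 61.7% substrate remains. Amber's dose is 8.00 times autumn's, so B = 1.10 and 33.2% substrate remains. All the catalyst equals 0.480% of the substrate charge, far less, so substrate and product hold nearly all of it. I commit to substrate leading blue at 61.7% and product leading amber at 66.8%.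

The forecast names substrate at 61% for blue and product at 61% for amber, on the ground that “Every run slows faster than substrate loss explains”. On amber my 66.8% stands higher than its figure.

Blue ended with substrate leading at 60.0%, and amber with product leading at 65.2%.

    substrate + free catalyst ⇌ catalyst intermediate A (K = 17.9 L mol⁻¹, k = 279 L mol⁻¹ s⁻¹)
    reagent + catalyst intermediate A → catalyst intermediate B (k = 99.0 L mol⁻¹ s⁻¹)
    catalyst intermediate B → by-product + catalyst intermediate C (k = 12.8 s⁻¹)
    catalyst intermediate C ⇌ catalyst intermediate D (K = 0.110, k = 9.17 s⁻¹)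
    catalyst intermediate D ⇌ free catalyst + product (K = 0.0260 M, k = 11.6 s⁻¹)
    crystals ⇌ product, rate k6*(cs6 - [product]) while solid is left; crystals form when [product] > cs6 (solubility = 36.0 mM, k = 0.581 s⁻¹)

At 12.0 min, amber held 82.2% of its catalyst as catalyst intermediate C, the resting state. Amber's final burn is 1.07. A neighbour like amber but charged with 4.1 × 10⁻⁴ M of free catalyst has 1.71 times amber's dose, 0.233 of a decade. With n = 0.752, its burn comes to 1.60, which leaves 20.2% substrate by the reckoning. That neighbour ended with 22.2% substrate.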